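## Retrosynthetic overview
1. C11=C12 (Wittig, last step): target ⇒ ring A C15 dienyl alcohol, used as its phosphonium salt, plus the all-E C25 aldehyde apo-12'-lycopenal.
2. C25 aldehyde ⇒ C10 dialdehyde plus an acyclic C15 phosphonium salt made from pseudoionone and a vinyl Grignard reagent.
3. C6–H ⇒ C6–O: the cis C5-OH/C6-chain pair comes from a dienyl oxirane by palladium/formate hydrogenolysis with inversion (new step). C7=C8 ⇒ Horner–Wadsworth–Emmons reaction on an epoxy aldehyde.
4. Key disconnection, C5–O and C6–O: nucleophilic epoxidation of a cyclopentene carbaldehyde anti to the isopropenyl group. This step installs the only heteroatom and controls both C5 and C6.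
5. Ring order: cyclopentane ring A first (ozonolysis/aldol ring contraction of (S)-limonene, which supplies C2). Oxirane ring B second, opened again two steps later.

Numbering: carotenoid numbering is used. Ring A is C2–C6: C2 carries the isopropenyl group, C5 carries CH3 and OH, and C6 carries the chain. The target is 2S,5S,6R, with isopropenyl trans to the chain and OH cis to the chain.

Assumption: commercial pseudoionone and the C5 phosphonate are E/Z mixtures rich in the isomers drawn; they are used as bought, and material derived from the minor Z isomers is removed at the first chromatographed or crystallised product.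

## Route

Step 1
Reactants: 1 (S)-(−)-limonene
Product: 2 (3S)-6-oxo-3-(prop-1-en-2-yl)heptanal
Conditions: O3 (1.0 equiv, Sudan Red 7B end point), CH2Cl2/MeOH 5:1, −78 °C; then Me2S, −78 °C to rt
Reagents that add atoms: ozone, [O-][O+]=O
Why: Ozonolysis with reductive work-up: the trisubstituted ring alkene is more electron-rich than the 1,1-disubstituted isopropenyl alkene and takes up the single equivalent of O3 first, and the stereocentre (later C2) is not touched.

Step 2
Reactants: 2 (3S)-6-oxo-3-(prop-1-en-2-yl)heptanal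
Product: 3 (5R)-2-methyl-5-(prop-1-en-2-yl)cyclopent-1-ene-1-carbaldehyde
Conditions: piperidine (0.2 equiv), AcOH (0.2 equiv), toluene, Dean–Stark, reflux, 2 h
Reagents that add atoms: none
Why: Amine-catalysed intramolecular aldol condensation (5-enolexo closure of the aldehyde enamine on the methyl ketone, then loss of water) forms ring A, and the hydrogen at the stereocentre is acidic in neither 2 nor 3, so the configuration holds.

Step 3
Reactants: 3 (5R)-2-methyl-5-(prop-1-en-2-yl)cyclopent-1-ene-1-carbaldehyde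
Product: 4 (1R,2R,5S)-5-methyl-2-(prop-1-en-2-yl)-6-oxabicyclo[3.1.0]hexane-1-carbaldehyde (oxirane oxygen trans to isopropenyl)
Conditions: 30% aq H2O2 (3 equiv), NaOH (0.3 equiv), MeOH, 0 °C to rt
Reagents that add atoms: hydrogen peroxide, OO
Why: Weitz–Scheffer nucleophilic epoxidation, the key C–O bond formation: HOO− adds reversibly to the β-carbon and the enolate closes onto oxygen on the ring face opposite the neighbouring isopropenyl group, which sets C5 as S and places the C6–O bond on that same face for the later relay, while the unactivated isopropenyl alkene does not react with a nucleophilic oxidant.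

Step 4
Reactants: 4 epoxy aldehyde; 5 triethyl 3-methyl-4-phosphonocrotonate [ethyl (2E)-4-(diethoxyphosphoryl)-3-methylbut-2-enoate]
Product: 6 ethyl (2E,4E)-3-methyl-5-[(1R,2R,5S)-5-methyl-2-(prop-1-en-2-yl)-6-oxabicyclo[3.1.0]hexan-1-yl]penta-2,4-dienoate
Conditions: 5 (1.3 equiv), LiN(SiMe3)2 (1.25 equiv), THF/DMPU, −78 °C to 0 °C
Reagents that add atoms: none
Why: Horner–Wadsworth–Emmons olefination: the stabilised allylic phosphonate anion adds to the non-enolisable aldehyde and loses phosphate to give C7=C8 as the E alkene (the minor 9Z isomer is removed by chromatography), and the oxirane with its two stereocentres is not touched.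

Step 5
Reactants: 6 epoxy dienoate
Product: 7 ethyl (2E,4E)-5-[(1R,2S,5S)-2-hydroxy-2-methyl-5-(prop-1-en-2-yl)cyclopentyl]-3-methylpenta-2,4-dienoate
Conditions: Pd2(dba)3·CHCl3 (2.5 mol %), n-Bu3P (5 mol %), HCO2H (5 equiv), Et3N (2 equiv), 1,4-dioxane, rt
Reagents that add atoms: none
Why: Proposed new method: formate hydrogenolysis of a dienyl oxirane (an ε,ζ-epoxy-2,4-dienoate) at a fully substituted ring carbon, in which zerovalent palladium ionises the allylic C6–O bond anti to oxygen (from the face that carries isopropenyl and CH3), HCO2H protonates the C5 alkoxide, formate binds to palladium and loses CO2, and the resulting Pd–H passes hydride to C6 on the palladium-bearing face before the metal can walk down the chain, since C6 is the only delivery site that keeps the dienoate conjugated and the 1:1 n-Bu3P:Pd ratio keeps formate inner-sphere, so net inversion at C6 puts the chain cis to OH and trans to isopropenyl (6R) with C7=C8 kept E; the closest known reaction type is the palladium/formate hydrogenolysis of mono-alkenyl oxiranes (γ,δ-epoxy enoates) to homoallylic alcohols with inversion (Tsuji–Shimizu type).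

Step 6
Reactants: 7 hydroxy dienoate
Product: 8 (2E,4E)-5-[(1R,2S,5S)-2-hydroxy-2-methyl-5-(prop-1-en-2-yl)cyclopentyl]-3-methylpenta-2,4-dien-1-ol
Conditions: i-Bu2AlH (3.3 equiv), CH2Cl2, −78 °C to −20 °C; aq potassium sodium tartrate
Reagents that add atoms: none
Why: 1,2-Reduction of the ester with i-Bu2AlH gives the primary allylic alcohol (the first equivalent is consumed by the free hydroxyl), and no alkene or stereocentre is affected.

Step 7
Reactants: 9 (3E,5E)-pseudoionone [(3E,5E)-6,10-dimethylundeca-3,5,9-trien-2-one]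
Product: 10 vinyl-ψ-ionol [(4E,6E)-3,7,11-trimethyldodeca-1,4,6,10-tetraen-3-ol, racemic at C3]
Conditions: CH2=CHMgBr (1.2 equiv), THF, −20 °C to 0 °C; aq NH4Cl
Reagents that add atoms: vinylmagnesium bromide, C=C[Mg]Br
Why: Grignard 1,2-addition to the dienone carbonyl gives the tertiary bis-allylic alcohol, whose racemic carbinol centre is erased in the next step.

Step 8
Reactants: 10 vinyl-ψ-ionol; 11 (2E,4E,6E)-2,7-dimethylocta-2,4,6-trienedial (C10 dialdehyde)
Product: 13 all-E apo-12'-lycopenal (C25 aldehyde), via acyclic C15 phosphonium bromide 12 (not isolated)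
Conditions: Ph3P·HBr (1.0 equiv), MeOH, rt, 16 h; then dosed together with NaOMe (1.1 equiv) into 11 (1.5 equiv), CH2Cl2/MeOH, 0 °C, Ar, dark; crystallise
Reagents that add atoms: none
Why: Acid-promoted allylic transposition (ionisation to the trienyl cation, then attack of Ph3P at the unhindered terminal carbon) gives the C15 salt, and the Wittig reaction of its ylide with excess dialdehyde stops at mono-olefination because the C25 aldehyde is more conjugated, less electrophilic, and crystallises as the all-E isomer.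

Step 9
Reactants: 8 ring A C15 diol; 13 all-E apo-12'-lycopenal
Product: 15 target CNP0222499.1, via ring A C15 phosphonium bromide 14 (not isolated)
Conditions: Ph3P·HBr (1.0 equiv), MeOH/CH2Cl2, 0 °C to rt; then 13 (0.95 equiv), NaOMe (1.1 equiv), 0 °C to rt, Ar, dark; reflux in EtOH 2 h (Z to E), crystallise
Reagents that add atoms: none
Why: The primary dienyl alcohol ionises far faster than the unactivated tertiary alcohol, so Ph3P·HBr gives the C11 phosphonium salt selectively, the Wittig reaction closes C11=C12, the hindered 11Z isomer relaxes thermally to all-E, and the three ring stereocentres lie away from the reacting sites and are kept.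

## Compound list
1 | (S)-(−)-limonene [(4S)-1-methyl-4-(prop-1-en-2-yl)cyclohex-1-ene] | C=C(C)[C@H]1CCC(C)=CC1 | starting material
2 | (3S)-6-oxo-3-(prop-1-en-2-yl)heptanal | C=C(C)[C@H](CC=O)CCC(C)=O | intermediate
3 | (5R)-2-methyl-5-(prop-1-en-2-yl)cyclopent-1-ene-1-carbaldehyde | C=C(C)[C@H]1CCC(C)=C1C=O | intermediate
4 | (1R,2R,5S)-5-methyl-2-(prop-1-en-2-yl)-6-oxabicyclo[3.1.0]hexane-1-carbaldehyde | C=C(C)[C@H]1CC[C@]2(C)O[C@]12C=O | intermediate
5 | triethyl 3-methyl-4-phosphonocrotonate [ethyl (2E)-4-(diethoxyphosphoryl)-3-methylbut-2-enoate] | CCOC(=O)/C=C(C)/CP(=O)(OCC)OCC | starting material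
6 | ethyl (2E,4E)-3-methyl-5-[(1R,2R,5S)-5-methyl-2-(prop-1-en-2-yl)-6-oxabicyclo[3.1.0]hexan-1-yl]penta-2,4-dienoate | C=C(C)[C@H]1CC[C@]2(C)O[C@]12/C=C/C(C)=C/C(=O)OCC | intermediate
7 | ethyl (2E,4E)-5-[(1R,2S,5S)-2-hydroxy-2-methyl-5-(prop-1-en-2-yl)cyclopentyl]-3-methylpenta-2,4-dienoate | C=C(C)[C@H]1CC[C@](C)(O)[C@@H]1/C=C/C(C)=C/C(=O)OCC | intermediate
8 | (2E,4E)-5-[(1R,2S,5S)-2-hydroxy-2-methyl-5-(prop-1-en-2-yl)cyclopentyl]-3-methylpenta-2,4-dien-1-ol | C=C(C)[C@H]1CC[C@](C)(O)[C@@H]1/C=C/C(C)=C/CO | intermediate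
9 | (3E,5E)-pseudoionone [(3E,5E)-6,10-dimethylundeca-3,5,9-trien-2-one] | CC(=O)/C=C/C=C(\C)CCC=C(C)C | starting material
10 | vinyl-ψ-ionol [(4E,6E)-3,7,11-trimethyldodeca-1,4,6,10-tetraen-3-ol, racemic] | C=CC(C)(O)/C=C/C=C(\C)CCC=C(C)C | intermediate
11 | (2E,4E,6E)-2,7-dimethylocta-2,4,6-trienedial | O=C/C(C)=C/C=C/C=C(C)/C=O | starting material
12 | [(2E,4E,6E)-3,7,11-trimethyldodeca-2,4,6,10-tetraen-1-yl]triphenylphosphonium bromide | [Br-].c1ccccc1[P+](c1ccccc1)(c1ccccc1)C/C=C(C)/C=C/C=C(\C)CCC=C(C)C | intermediate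
13 | apo-12'-lycopenal [(2E,4E,6E,8E,10E,12E,14E)-2,7,11,15,19-pentamethylicosa-2,4,6,8,10,12,14,18-octaenal] | O=C/C(C)=C/C=C/C=C(C)/C=C/C=C(C)/C=C/C=C(\C)CCC=C(C)C | intermediate
14 | {(2E,4E)-5-[(1R,2S,5S)-2-hydroxy-2-methyl-5-(prop-1-en-2-yl)cyclopentyl]-3-methylpenta-2,4-dien-1-yl}triphenylphosphonium bromide | C=C(C)[C@H]1CC[C@](C)(O)[C@@H]1/C=C/C(C)=C/C[P+](c1ccccc1)(c1ccccc1)c1ccccc1.[Br-] | intermediate
15 | (all-E,2S,5S,6R)-1,16-didehydro-2,6-cyclolycopen-5-ol [(1S,2R,3S)-1-methyl-3-(prop-1-en-2-yl)-2-(all-E-3,7,12,16,20,24-hexamethylpentacosa-1,3,5,7,9,11,13,15,17,19,23-undecaen-1-yl)cyclopentan-1-ol] | C=C(C)[C@H]1CC[C@](C)(O)[C@@H]1/C=C/C(C)=C/C=C/C(C)=C/C=C/C=C(C)/C=C/C=C(C)/C=C/C=C(\C)CCC=C(C)C | target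

## Step count
Total steps: 9, with no protecting groups.
Longest linear sequence: 7 (steps 1–6, then step 9).

## Three steps most likely to fail

**Step 5 (the proposed new step).**
- Hydride may be delivered at C8 or C10 after the palladium migrates along the pentadienyl system.
- Ionisation may be slow on the face flanked by isopropenyl and CH3.
- Elimination to a triene may compete.

The fallback sets out from 4 and comes back at 7, using known chemistry only. Compound 4 is condensed with 1-(triphenylphosphoranylidene)propan-2-one (toluene, 80 °C) to give the γ,δ-epoxy enone (E)-4-[(1R,2R,5S)-5-methyl-2-(prop-1-en-2-yl)-6-oxabicyclo[3.1.0]hexan-1-yl]but-3-en-2-one F1. This is a mono-alkenyl oxirane, the class for which palladium/formate hydrogenolysis with inversion is established. The same Pd2(dba)3·CHCl3/n-Bu3P/HCO2H/Et3N system then gives the δ-hydroxy enone (E)-4-[(1R,2S,5S)-2-hydroxy-2-methyl-5-(prop-1-en-2-yl)cyclopentyl]but-3-en-2-one F2. A Horner–Wadsworth–Emmons reaction of F2 with triethyl phosphonoacetate (NaH, THF, 2.2 equiv of anion) builds C9=C10 afterwards and gives 7 once the 9Z isomer is separated. This costs one more step.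

**Step 3.**
- Addition to the tetrasubstituted β-carbon may be slow.
- HOO− may attack the aldehyde instead.
- The facial ratio may be only moderate.

The fallback sets out from 3 and comes back at 4. It replaces conjugate epoxidation with a hydroxyl-directed electrophilic epoxidation. Luche reduction (NaBH4, CeCl3·7H2O, MeOH, 0 °C) gives the allylic alcohol [(5R)-2-methyl-5-(prop-1-en-2-yl)cyclopent-1-en-1-yl]methanol F3. VO(acac)2 (2 mol %) with t-BuOOH in toluene at 0 °C epoxidises only the allylic-alcohol alkene, on the face away from isopropenyl, giving [(1S,2R,5S)-5-methyl-2-(prop-1-en-2-yl)-6-oxabicyclo[3.1.0]hexan-1-yl]methanol F4. Dess–Martin periodinane (CH2Cl2, NaHCO3) then returns 4.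

**Step 9.**
- Acid may protonate the isopropenyl group.
- The cis C5 hydroxyl may trap the dienyl cation at C9 to form a cyclic ether.
- The one-pot ylide formation may give a poor E/Z ratio or a low yield.

The fallback sets out from 8 and 13 and comes back at 15. It reverses the polarity of the coupling so that the ring fragment never sees acid. Compound 8 is oxidised with MnO2 (CH2Cl2, rt) to (2E,4E)-5-[(1R,2S,5S)-2-hydroxy-2-methyl-5-(prop-1-en-2-yl)cyclopentyl]-3-methylpenta-2,4-dienal F5. Compound 13 is reduced with NaBH4 (EtOH/THF, 0 °C) to all-E apo-12'-lycopenol F6. F6 is converted with Ph3P·HBr (MeOH/CH2Cl2, rt) into the C25 phosphonium bromide F7. A Wittig reaction of F7 with F5 (NaOMe, CH2Cl2/MeOH, 0 °C to rt, then thermal Z to E equilibration) forms the same C11=C12 bond and gives 15.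

## Further compounds
F1 | step 5 | (E)-4-[(1R,2R,5S)-5-methyl-2-(prop-1-en-2-yl)-6-oxabicyclo[3.1.0]hexan-1-yl]but-3-en-2-one | C=C(C)[C@H]1CC[C@]2(C)O[C@]12/C=C/C(C)=O
F2 | step 5 | (E)-4-[(1R,2S,5S)-2-hydroxy-2-methyl-5-(prop-1-en-2-yl)cyclopentyl]but-3-en-2-one | C=C(C)[C@H]1CC[C@](C)(O)[C@@H]1/C=C/C(C)=O
F3 | step 3 | [(5R)-2-methyl-5-(prop-1-en-2-yl)cyclopent-1-en-1-yl]methanol | C=C(C)[C@H]1CCC(C)=C1CO
F4 | step 3 | [(1S,2R,5S)-5-methyl-2-(prop-1-en-2-yl)-6-oxabicyclo[3.1.0]hexan-1-yl]methanol | C=C(C)[C@H]1CC[C@]2(C)O[C@]12CO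
F5 | step 9 | (2E,4E)-5-[(1R,2S,5S)-2-hydroxy-2-methyl-5-(prop-1-en-2-yl)cyclopentyl]-3-methylpenta-2,4-dienal | C=C(C)[C@H]1CC[C@](C)(O)[C@@H]1/C=C/C(C)=C/C=O
F6 | step 9 | all-E apo-12'-lycopenol [(2E,4E,6E,8E,10E,12E,14E)-2,7,11,15,19-pentamethylicosa-2,4,6,8,10,12,14,18-octaen-1-ol] | OC/C(C)=C/C=C/C=C(C)/C=C/C=C(C)/C=C/C=C(\C)CCC=C(C)C
F7 | step 9 | [(2E,4E,6E,8E,10E,12E,14E)-2,7,11,15,19-pentamethylicosa-2,4,6,8,10,12,14,18-octaen-1-yl]triphenylphosphonium bromide | [Br-].c1ccccc1[P+](c1ccccc1)(c1ccccc1)C/C(C)=C/C=C/C=C(C)/C=C/C=C(C)/C=C/C=C(\C)CCC=C(C)C
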